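A direct plan would follow the two chalcone halves of the target: it would dimerise the O-benzylated, ring-brominated chalcone A1 with FeCl3 (trivalent iron) at its two α-carbons (C3–C4), let each ketone oxygen capture the quinone methide of the other half to reach the twofold-symmetric diketo-diol A2 (in equilibrium with its bis-hemiketal), reduce one hemiketal with Et3SiH/BF3·OEt2 to the racemic oxolane A3, separate the enantiomers on a chiral phase, and remove benzyl groups and bromine by hydrogenolysis.
Weak step 1, the oxidative α–α dimerisation that forms C3–C4: the pairing of two phenoxyl radicals would offer no handle for like against unlike coupling or for absolute configuration, would have no close precedent on chalcones, and would need four bromine atoms that only block positions and must be removed again.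
Weak step 2, the reduction of only one of two symmetry-equivalent hemiketals: the stop after one site and the facial selectivity would rest on a strain argument alone.
Weak step 3, the separation of enantiomers one step before the end: half of the most advanced material would be discarded.

Retrosynthetic overview (oxolane numbering of the target: O1, C2 with 4-hydroxyphenyl, C3 with the aroyl group, C4 with the carbinol side chain, C5 with 2,4-dihydroxyphenyl).
The unit C5–C4–C3–C(=O) is read as succinic acid, C2 and the carbinol carbon as two molecules of one aldehyde, and the two resorcinol rings (on C5 and on the ketone carbon) as one aryl bromide used twice, first as its lithium and then as its magnesium derivative.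
Key disconnection: an auxiliary-controlled double aldol forms C2–C3 and C4–C(carbinol), and bis-lactonisation forms O1–C5 and the carbinol O–acyl bond, giving a cis-fused 3,7-dioxabicyclo[3.3.0]octane-2,6-dione with four of the five stereocentres.
Ring order: the future oxolane ring closes first, as a γ-lactone, together with a second γ-lactone that clamps C3 and C4 cis and masks the carbinol; the first aryl addition and exo hydride delivery set C5; the second aryl addition opens the clamp to the aryl ketone and the free carbinol.
The weak steps are avoided by design: C3–C4 is bought and not made by radical pairing (no blocking bromine), the absolute configuration comes from a recoverable auxiliary in the second step (no resolution), and the two carboxyl carbons are converted one after the other, so a reduction never has to choose between two hemiketals.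
Key step: step 2

Assumption: the (2R,5R) auxiliary is taken to shield the enolate face that leads to the (1R,4R,5R,8R) bis-lactone; if the sense of induction should prove opposite, the (2S,5S) antipode would be used with no other change.
Assumption: compounds 1, 2, 4, 9 and 10 are taken as commercially available.

Step 1
Reactants: 1 succinyl chloride; 2 (2R,5R)-2,5-bis(methoxymethyl)pyrrolidine
Product: 3 1,4-bis[(2R,5R)-2,5-bis(methoxymethyl)pyrrolidin-1-yl]butane-1,4-dione
Conditions: 2 (2.1 equiv), K2CO3, CH2Cl2, 0 °C to rt
Reagents that add atoms: none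
Why: Schotten–Baumann-type N-acylation of the secondary amine by the diacid chloride should give the twofold-symmetric bis-amide; no stereocentre is formed, and the two pyrrolidine units later serve as recoverable chiral auxiliaries.

Step 2
Reactants: 3 1,4-bis[(2R,5R)-2,5-bis(methoxymethyl)pyrrolidin-1-yl]butane-1,4-dione; 4 4-(benzyloxy)benzaldehyde (two molecules)
Product: 8 (1R,4R,5R,8R)-4,8-bis[4-(benzyloxy)phenyl]-3,7-dioxabicyclo[3.3.0]octane-2,6-dione, via dilithium dienolate 5 (not isolated), via zirconium dienolate 6 (not isolated), via bis-aldol diamide 7 (not isolated)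
Conditions: LiN(iPr)2 (2.2 equiv), THF, −78 to −20 °C; Cp2ZrCl2 (2.2 equiv), −78 °C; 4 (2.2 equiv), −78 to −40 °C; then 2 M HCl, dioxane, 70 °C
Reagents that add atoms: none
Why: Two equivalents of LiN(iPr)2 should turn the succinamide into the conjugated (Z,Z)-dienolate 5, which is transmetalated to the zirconium dienolate 6; each amide enolate then adds to one molecule of 4 through a closed chair (Zimmerman–Traxler) transition state to give the syn,syn bis-aldol 7, and acid lets each hydroxyl group attack the amide carbonyl in its γ-position (N to O acyl transfer), which releases 2 and closes the two γ-lactones. The closest known chemistry is the double aldol of tetraalkylsuccinamide dianions with aromatic aldehydes followed by acid lactonisation to 4,8-diaryl-3,7-dioxabicyclo[3.3.0]octane-2,6-diones, together with the syn-selective aldol addition of zirconium enolates of amides of C2-symmetric 2,5-disubstituted pyrrolidines. Both rings close in the 5-exo-trig mode at an amide carbonyl carbon: the ring C1–C2–O3–C4–C5 masks the later ketone carbon and carbinol, and the ring C5–C6–O7–C8–C1 is the oxolane ring of the target at the lactone oxidation level. C1 and C5 (C3 and C4 of the target) are set by the auxiliary, which shields the same face of both enolates and so gives the like pair, and C8 and C4 (C2 and the carbinol carbon of the target) are set by the chair transition state of the (Z)-enolate, which makes each aldol syn and so places each aryl group exo on the bicycle. The selectivity needed is like over unlike at C1/C5 and one aldol per enolate: the two identical auxiliaries secure the first, only the like,syn,syn bis-aldol can close two cis-fused lactones (other isomers stay behind as separable hydroxy amides), and the dienolate keeps each amide inert to the neighbouring aldolate until both C–C bonds are made. In one operation the step should form C2–C3 and C4–C(carbinol) of the target, both lactone rings and four of the five stereocentres from a succinic acid derivative and two molecules of one aldehyde.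

Step 3
Reactants: 9 4-bromobenzene-1,3-diol; 10 benzyl bromide
Product: 11 2,4-bis(benzyloxy)-1-bromobenzene
Conditions: BnBr (2.3 equiv), K2CO3, DMF, 60 °C
Reagents that add atoms: benzyl bromide (10), BrCc1ccccc1
Why: Williamson ether synthesis on both phenols should give the aryl bromide from which the two arylmetal reagents that deliver the resorcinol rings are made; no stereocentre is involved.

Step 4
Reactants: 8 (1R,4R,5R,8R)-4,8-bis[4-(benzyloxy)phenyl]-3,7-dioxabicyclo[3.3.0]octane-2,6-dione; 11 2,4-bis(benzyloxy)-1-bromobenzene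
Product: 13 (1R,4R,5R,8R)-6-[2,4-bis(benzyloxy)phenyl]-4,8-bis[4-(benzyloxy)phenyl]-6-hydroxy-3,7-dioxabicyclo[3.3.0]octan-2-one (hemiketal carbon C6 not fixed), via [2,4-bis(benzyloxy)phenyl]lithium 12 (not isolated)
Conditions: 11 (1.0 equiv), n-BuLi (1.0 equiv), THF, −78 °C; transfer into 8 (1.3 equiv), THF, −78 °C; AcOH, −78 °C
Reagents that add atoms: none
Why: Bromine–lithium exchange gives 12, whose 1,2-addition to a γ-lactone carbonyl should stop at the tetrahedral lithium lactolate at −78 °C (aryllithium addition to a lactone to give a lactol); the two carbonyl groups of 8 are homotopic, so only one mono-adduct can form, inverse addition to an excess of recoverable 8 keeps double addition low, and no configurationally fixed stereocentre is created.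

Step 5
Reactants: 13 (1R,4R,5R,8R)-6-[2,4-bis(benzyloxy)phenyl]-4,8-bis[4-(benzyloxy)phenyl]-6-hydroxy-3,7-dioxabicyclo[3.3.0]octan-2-one
Product: 15 (1R,4R,5S,6R,8R)-6-[2,4-bis(benzyloxy)phenyl]-4,8-bis[4-(benzyloxy)phenyl]-3,7-dioxabicyclo[3.3.0]octan-2-one, via oxocarbenium ion 14 (not isolated)
Conditions: Et3SiH (3 equiv), BF3·OEt2 (1.5 equiv), CH2Cl2, −78 °C; Et3N then NaHCO3 (aq) at −78 °C
Reagents that add atoms: none
Why: Ionic hydrogenation of a cyclic hemiketal (Lewis-acid-mediated reductive deoxygenation with a silane): BF3 should ionise 13 to the aryl-stabilised oxocarbenium ion 14, and Et3SiH should deliver hydride to the convex (exo) face of the cis-fused bicycle, opposite the lactone ring, so that the aryl group at C6 (C5 of the target) ends endo, cis to the C4 side chain, as in the reduction of aryl hemiketals in the furofuran lignan series; only one hemiketal is present, so no choice of site arises.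

Step 6
Reactants: 15 (1R,4R,5S,6R,8R)-6-[2,4-bis(benzyloxy)phenyl]-4,8-bis[4-(benzyloxy)phenyl]-3,7-dioxabicyclo[3.3.0]octan-2-one; 11 2,4-bis(benzyloxy)-1-bromobenzene
Product: 18 [2,4-bis(benzyloxy)phenyl]{(2R,3R,4R,5R)-5-[2,4-bis(benzyloxy)phenyl]-2-[4-(benzyloxy)phenyl]-4-[(R)-[4-(benzyloxy)phenyl](hydroxy)methyl]oxolan-3-yl}methanone, via [2,4-bis(benzyloxy)phenyl]magnesium bromide 16 (not isolated), via lactol 17 (not isolated)
Conditions: 11 (1.5 equiv), Mg turnings, LiCl, THF, rt; then 15, THF, −20 to 0 °C; AcOH, −20 °C
Reagents that add atoms: none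
Why: LiCl-assisted insertion of magnesium into the C–Br bond of 11 gives the Grignard reagent 16, which is less basic than an aryllithium and should add once to the remaining γ-lactone (arylmagnesium addition to a lactone that stops at the lactol stage, as in the synthesis of aryl C-glycosides from sugar lactones), since the ortho-substituted and α-branched aryl ketone that any opening of the magnesium lactolate would give is too hindered for a second addition; protonation gives lactol 17, which opens to the γ-hydroxy ketone 18, so that one operation sets free both the aryl ketone on C3 and the carbinol of the C4 side chain, no stereocentre is formed or broken (the C–O bond of the carbinol carbon is not touched), and the mild reagent together with the cold acetic acid quench keeps the now enolisable C3 from epimerising.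

Step 7
Reactants: 18 [2,4-bis(benzyloxy)phenyl]{(2R,3R,4R,5R)-5-[2,4-bis(benzyloxy)phenyl]-2-[4-(benzyloxy)phenyl]-4-[(R)-[4-(benzyloxy)phenyl](hydroxy)methyl]oxolan-3-yl}methanone
Product: 19 (2,4-dihydroxyphenyl){(2R,3R,4R,5R)-5-(2,4-dihydroxyphenyl)-4-[(R)-hydroxy(4-hydroxyphenyl)methyl]-2-(4-hydroxyphenyl)oxolan-3-yl}methanone (CNP0244141.1)
Conditions: H2 (1 atm), Pd/C, EtOAc–MeOH, rt, stopped at the calculated uptake
Reagents that add atoms: none
Why: Heterogeneous catalytic hydrogenolysis of the six aryl benzyl ethers under neutral conditions should leave the two benzylic C–O bonds of the ring, the benzylic carbinol and the aryl ketone intact, as in the debenzylation of phenolic 2,5-diaryloxolane lignans; no stereocentre is touched.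

Compound list
1 | succinyl chloride (butanedioyl dichloride) | O=C(Cl)CCC(=O)Cl | starting material
2 | (2R,5R)-2,5-bis(methoxymethyl)pyrrolidine | COC[C@H]1CC[C@H](COC)N1 | starting material
3 | 1,4-bis[(2R,5R)-2,5-bis(methoxymethyl)pyrrolidin-1-yl]butane-1,4-dione | COC[C@H]1CC[C@H](COC)N1C(=O)CCC(=O)N1[C@@H](COC)CC[C@@H]1COC | intermediate
4 | 4-(benzyloxy)benzaldehyde | O=Cc1ccc(OCc2ccccc2)cc1 | starting material
5 | dilithium (1Z,3Z)-1,4-bis[(2R,5R)-2,5-bis(methoxymethyl)pyrrolidin-1-yl]buta-1,3-diene-1,4-diolate | [Li]O/C(N1[C@@H](COC)CC[C@@H]1COC)=C\C=C(/O[Li])N1[C@@H](COC)CC[C@@H]1COC | intermediate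
6 | bis(chlorozirconocene) (1Z,3Z)-dienolate of 3 (cyclopentadienyl rings drawn σ-bonded in the SMILES) | Cl[Zr](C1C=CC=C1)(C1C=CC=C1)O/C(N1[C@@H](COC)CC[C@@H]1COC)=C\C=C(/O[Zr](Cl)(C1C=CC=C1)C1C=CC=C1)N1[C@@H](COC)CC[C@@H]1COC | intermediate
7 | (2R,3R)-2,3-bis{(R)-[4-(benzyloxy)phenyl](hydroxy)methyl}-1,4-bis[(2R,5R)-2,5-bis(methoxymethyl)pyrrolidin-1-yl]butane-1,4-dione | O=C(N1[C@@H](COC)CC[C@@H]1COC)[C@@H]([C@@H](O)c1ccc(OCc2ccccc2)cc1)[C@H]([C@@H](O)c1ccc(OCc2ccccc2)cc1)C(=O)N1[C@@H](COC)CC[C@@H]1COC | intermediate
8 | (1R,4R,5R,8R)-4,8-bis[4-(benzyloxy)phenyl]-3,7-dioxabicyclo[3.3.0]octane-2,6-dione, cis-fused, both aryl groups exo | O=C2[C@@H]1[C@H]([C@@H](O2)c3ccc(OCc4ccccc4)cc3)C(=O)O[C@H]1c1ccc(OCc2ccccc2)cc1 | intermediate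
9 | 4-bromobenzene-1,3-diol | Oc1ccc(Br)c(O)c1 | starting material
10 | benzyl bromide | BrCc1ccccc1 | starting material
11 | 2,4-bis(benzyloxy)-1-bromobenzene | Brc1ccc(OCc2ccccc2)cc1OCc1ccccc1 | intermediate
12 | [2,4-bis(benzyloxy)phenyl]lithium | [Li]c1ccc(OCc2ccccc2)cc1OCc1ccccc1 | intermediate
13 | (1R,4R,5R,8R)-6-[2,4-bis(benzyloxy)phenyl]-4,8-bis[4-(benzyloxy)phenyl]-6-hydroxy-3,7-dioxabicyclo[3.3.0]octan-2-one, hemiketal carbon C6 not fixed | O=C2[C@@H]1[C@H]([C@@H](O2)c3ccc(OCc4ccccc4)cc3)C(O)(c3ccc(OCc4ccccc4)cc3OCc3ccccc3)O[C@H]1c1ccc(OCc2ccccc2)cc1 | intermediate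
14 | cyclic oxocarbenium ion formed from 13 by loss of hydroxide at C6 (O7=C6 cation carrying the 2,4-bis(benzyloxy)phenyl group) | O=C2[C@@H]1[C@H]([C@@H](O2)c3ccc(OCc4ccccc4)cc3)C(c3ccc(OCc4ccccc4)cc3OCc3ccccc3)=[O+][C@H]1c1ccc(OCc2ccccc2)cc1 | intermediate
15 | (1R,4R,5S,6R,8R)-6-[2,4-bis(benzyloxy)phenyl]-4,8-bis[4-(benzyloxy)phenyl]-3,7-dioxabicyclo[3.3.0]octan-2-one, aryl at C6 endo, aryl groups at C4 and C8 exo | O=C2[C@@H]1[C@H]([C@@H](O2)c3ccc(OCc4ccccc4)cc3)[C@H](c3ccc(OCc4ccccc4)cc3OCc3ccccc3)O[C@H]1c1ccc(OCc2ccccc2)cc1 | intermediate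
16 | [2,4-bis(benzyloxy)phenyl]magnesium bromide, formed and used as its LiCl complex in THF | Br[Mg]c1ccc(OCc2ccccc2)cc1OCc1ccccc1 | intermediate
17 | (1R,4R,5S,6R,8R)-2,6-bis[2,4-bis(benzyloxy)phenyl]-4,8-bis[4-(benzyloxy)phenyl]-3,7-dioxabicyclo[3.3.0]octan-2-ol, hemiketal carbon C2 not fixed, ring tautomer of 18 | OC2(c3ccc(OCc4ccccc4)cc3OCc3ccccc3)[C@@H]1[C@H]([C@@H](O2)c3ccc(OCc4ccccc4)cc3)[C@H](c3ccc(OCc4ccccc4)cc3OCc3ccccc3)O[C@H]1c1ccc(OCc2ccccc2)cc1 | intermediate
18 | [2,4-bis(benzyloxy)phenyl]{(2R,3R,4R,5R)-5-[2,4-bis(benzyloxy)phenyl]-2-[4-(benzyloxy)phenyl]-4-[(R)-[4-(benzyloxy)phenyl](hydroxy)methyl]oxolan-3-yl}methanone | O=C(c1ccc(OCc2ccccc2)cc1OCc1ccccc1)[C@@H]1[C@H]([C@@H](O)c2ccc(OCc3ccccc3)cc2)[C@H](c2ccc(OCc3ccccc3)cc2OCc2ccccc2)O[C@H]1c1ccc(OCc2ccccc2)cc1 | intermediate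
19 | (2,4-dihydroxyphenyl){(2R,3R,4R,5R)-5-(2,4-dihydroxyphenyl)-4-[(R)-hydroxy(4-hydroxyphenyl)methyl]-2-(4-hydroxyphenyl)oxolan-3-yl}methanone | O=C(c1ccc(O)cc1O)[C@@H]1[C@H]([C@@H](O)c2ccc(O)cc2)[C@H](c2ccc(O)cc2O)O[C@H]1c1ccc(O)cc1 | target

Total step count: 7. Longest linear sequence: 6 steps (steps 1, 2, 4, 5, 6, 7); step 3 is a one-step side branch.

Steps most likely to fail

Step 2. Facial control may be lost in the second aldol addition if the stereocentre set by the first addition works against the auxiliary. The second deprotonation may also be incomplete, and acid may eliminate water from the benzylic aldol in competition with lactonisation. The fallback sets out from 4 and builds the bicycle one lactone at a time. Condensation of 4 with succinic anhydride (ZnCl2, Et3N, CH2Cl2) gives the racemic trans-paraconic acid, which is resolved at this first stage as its salt with one enantiomer of 1-phenylethylamine to give (2R,3R)-2-[4-(benzyloxy)phenyl]-5-oxooxolane-3-carboxylic acid F1. Its dianion (LiN(SiMe3)2, 2.2 equiv, THF, −78 °C) adds at the lactone α-carbon to a second molecule of 4, anti to the carboxylate, to give (2R,3R,4S)-2-[4-(benzyloxy)phenyl]-4-{[4-(benzyloxy)phenyl](hydroxy)methyl}-5-oxooxolane-3-carboxylic acid F2. DBU then equilibrates the lactone α-carbon, and TsOH in toluene closes the second lactone, which is possible only from the 3,4-cis isomer. The carbinol centre should converge on the exo aryl isomer by reversible ionisation of the 4-(benzyloxy)benzylic C–O bond, and the sequence comes back to the route at 8.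

Step 4. The aryllithium may add to both lactone carbonyl groups, or may deprotonate alpha to a lactone, which would be followed by β-elimination of the neighbouring acyloxy group. The fallback sets out from 8. One equivalent of LiOH (THF–H2O, 0 °C) opens one of the two equivalent lactones to (2R,3R,4R)-2-[4-(benzyloxy)phenyl]-4-{(R)-[4-(benzyloxy)phenyl](hydroxy)methyl}-5-oxooxolane-3-carboxylic acid F3, kept as its dried dilithium salt. Its carboxylate resists a second attack, so 12 (made from 11 and n-BuLi) can add only to the one remaining lactone. Acidification re-closes the cis hydroxy acid to the lactone, and the sequence comes back to the route at 13.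

Step 6. The arylmagnesium reagent may be too sluggish at the hindered lactone carbonyl group or may deprotonate the lactone α-carbon instead of adding, or the tetrahedral adduct may collapse early, which would allow a second addition or epimerisation at C3. The fallback sets out from 15. Me(MeO)NH·HCl and AlMe3 (CH2Cl2, 0 °C) open the lactone to (2R,3R,4R,5R)-5-[2,4-bis(benzyloxy)phenyl]-2-[4-(benzyloxy)phenyl]-4-{(R)-[4-(benzyloxy)phenyl](hydroxy)methyl}-N-methoxy-N-methyloxolane-3-carboxamide F4. Two equivalents of the aryllithium 12 (made from 11 and n-BuLi as in step 4; the first is consumed by the hydroxyl group) then give the ketone through the stable chelated adduct, and the sequence comes back to the route at 18.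

Further compounds
F1 | step 2 | (2R,3R)-2-[4-(benzyloxy)phenyl]-5-oxooxolane-3-carboxylic acid | O=C(O)[C@@H]1CC(=O)O[C@H]1c1ccc(OCc2ccccc2)cc1
F2 | step 2 | (2R,3R,4S)-2-[4-(benzyloxy)phenyl]-4-{[4-(benzyloxy)phenyl](hydroxy)methyl}-5-oxooxolane-3-carboxylic acid, carbinol carbon as a mixture | O=C(O)[C@@H]1[C@@H](C(O)c2ccc(OCc3ccccc3)cc2)C(=O)O[C@H]1c1ccc(OCc2ccccc2)cc1
F3 | step 4 | (2R,3R,4R)-2-[4-(benzyloxy)phenyl]-4-{(R)-[4-(benzyloxy)phenyl](hydroxy)methyl}-5-oxooxolane-3-carboxylic acid, used as its dilithium salt | O=C(O)[C@@H]1[C@H]([C@@H](O)c2ccc(OCc3ccccc3)cc2)C(=O)O[C@H]1c1ccc(OCc2ccccc2)cc1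
F4 | step 6 | (2R,3R,4R,5R)-5-[2,4-bis(benzyloxy)phenyl]-2-[4-(benzyloxy)phenyl]-4-{(R)-[4-(benzyloxy)phenyl](hydroxy)methyl}-N-methoxy-N-methyloxolane-3-carboxamide | CON(C)C(=O)[C@@H]1[C@H]([C@@H](O)c2ccc(OCc3ccccc3)cc2)[C@H](c2ccc(OCc3ccccc3)cc2OCc2ccccc2)O[C@H]1c1ccc(OCc2ccccc2)cc1
A1 | direct plan | (E)-1-[2,4-bis(benzyloxy)phenyl]-3-(3,5-dibromo-4-hydroxyphenyl)prop-2-en-1-one | O=C(/C=C/c1cc(Br)c(O)c(Br)c1)c1ccc(OCc2ccccc2)cc1OCc1ccccc1
A2 | direct plan | rac-(2R,3R)-1,4-bis[2,4-bis(benzyloxy)phenyl]-2,3-bis[(R)-(3,5-dibromo-4-hydroxyphenyl)(hydroxy)methyl]butane-1,4-dione | O=C(c1ccc(OCc2ccccc2)cc1OCc1ccccc1)[C@@H]([C@@H](O)c1cc(Br)c(O)c(Br)c1)[C@H]([C@@H](O)c1cc(Br)c(O)c(Br)c1)C(=O)c1ccc(OCc2ccccc2)cc1OCc1ccccc1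
A3 | direct plan | rac-[2,4-bis(benzyloxy)phenyl]{(2R,3R,4R,5R)-5-[2,4-bis(benzyloxy)phenyl]-2-(3,5-dibromo-4-hydroxyphenyl)-4-[(R)-(3,5-dibromo-4-hydroxyphenyl)(hydroxy)methyl]oxolan-3-yl}methanone | O=C(c1ccc(OCc2ccccc2)cc1OCc1ccccc1)[C@@H]1[C@H]([C@@H](O)c2cc(Br)c(O)c(Br)c2)[C@H](c2ccc(OCc3ccccc3)cc2OCc2ccccc2)O[C@H]1c1cc(Br)c(O)c(Br)c1
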